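**Assumption:** the phosphorus-bearing carbon (C2 of 12–21, F1, F2) is an inconsequential 1:1 epimer mixture that the olefination removes, so it is written without configuration. Compounds 1, 6, 9 and 25 are taken as purchased. Locants in each name are those of that compound's own name.

## Retrosynthetic overview

1. The target comes from the C2-epimeric threo epoxy alcohol by Mitsunobu inversion with 3-methylbut-2-enoic acid; the CH2OH comes from a ring enoate.
2. The 11-membered carbocycle is closed by intramolecular Horner–Wadsworth–Emmons olefination (C7=C8); the oxirane is made just before, on the open chain, by hydroxyl-directed epoxidation. Ring order: oxirane, then carbocycle.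
3. The quaternary C5 and the (E)-C3=C4 alkene come from a Claisen rearrangement of the vinyl ether of a secondary allylic alcohol (1,3-chirality transfer).
4. That alcohol comes from Nozaki–Hiyama–Kishi union of an (E)-vinyl iodide (from 6-methylhept-5-en-2-one) with an α-silyloxy aldehyde.
5. The aldehyde comes from a Z-selective Wittig reaction on the methyl ketone of (R)-glycerate acetonide, the only purchased stereocentre.

## Route

Step 1
Reactants: 1 6-methylhept-5-en-2-one
Product: 3 6-methylhept-5-en-1-yne, via enol phosphate 2 (not isolated)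
Conditions: LDA (1.05 equiv), THF, −78 °C; ClP(O)(OEt)2; then LDA (2.3 equiv), −78 °C → rt
Reagents that add atoms: diethyl chlorophosphate CCOP(=O)(Cl)OCC (its atoms stay only in 2)
Why: Kinetic enolisation at the methyl group, O-phosphorylation and LDA-induced elimination of diethyl phosphate (Negishi methyl-ketone-to-alkyne synthesis) give the terminal alkyne without touching the trisubstituted alkene.

Step 2
Reactants: 3 6-methylhept-5-en-1-yne
Product: 5 (1E)-1-iodo-2,6-dimethylhepta-1,5-diene, via alkenylalane 4 (not isolated)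
Conditions: Me3Al (2 equiv), Cp2ZrCl2 (0.25 equiv), CH2Cl2, 0 °C → rt; then I2, THF, −30 → 0 °C
Reagents that add atoms: trimethylaluminium C[Al](C)C; iodine II
Why: Negishi Zr-catalysed carboalumination adds Me and Al syn across the alkyne with Me on the internal carbon, and iodinolysis of the C–Al bond with retention fixes the E geometry.

Step 3
Reactants: 6 methyl (4R)-2,2-dimethyl-1,3-dioxolane-4-carboxylate
Product: 8 1-[(4R)-2,2-dimethyl-1,3-dioxolan-4-yl]ethan-1-one, via Weinreb amide 7 (not isolated)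
Conditions: MeNH(OMe)·HCl (1.5 equiv), i-PrMgCl (3.0 equiv), THF, −20 °C; then MeMgBr (2 equiv), −20 → 0 °C
Reagents that add atoms: N,O-dimethylhydroxylamine hydrochloride CNOC.Cl (its atoms stay only in 7); methylmagnesium bromide C[Mg]Br
Why: In situ Weinreb amide formation followed by a single Grignard addition through the chelated tetrahedral intermediate gives the methyl ketone without over-addition and without touching the purchased stereocentre.

Step 4
Reactants: 8 1-[(4R)-2,2-dimethyl-1,3-dioxolan-4-yl]ethan-1-one; 9 (4-carboxybutyl)triphenylphosphonium bromide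
Product: 11 methyl (5Z)-6-[(4S)-2,2-dimethyl-1,3-dioxolan-4-yl]hept-5-enoate, via sodium carboxylate 10 (not isolated)
Conditions: 9 (2.2 equiv), NaHMDS (4.4 equiv), THF, 0 °C; 8, −78 °C → rt; then MeI, DMF, rt
Reagents that add atoms: iodomethane CI; sodium bis(trimethylsilyl)amide C[Si](C)(C)[N-][Si](C)(C)C.[Na+] (its sodium stays only in 10)
Why: Wittig olefination of an α-alkoxy methyl ketone with a salt-free non-stabilised ylide is Z-selective (Still–Sreekumar), and the carboxylate is O-methylated in the same flask; the dioxolane stereocentre is untouched (its CIP label changes R→S only).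

Step 5
Reactants: 11 methyl (5Z)-6-[(4S)-2,2-dimethyl-1,3-dioxolan-4-yl]hept-5-enoate
Product: 13 methyl (5Z)-2-(diethoxyphosphoryl)-6-[(4S)-2,2-dimethyl-1,3-dioxolan-4-yl]hept-5-enoate, via phosphonite 12 (not isolated)
Conditions: LDA (1.1 equiv), THF, −78 °C; ClP(OEt)2, −78 °C → rt; then 30% H2O2, 0 °C
Reagents that add atoms: diethyl chlorophosphite CCOP(Cl)OCC; hydrogen peroxide OO
Why: The ester enolate is phosphinylated at carbon by the soft P(III) chloride and the phosphonite is oxidised to the phosphonate (Wiemer C–P bond formation), installing the Horner–Wadsworth–Emmons handle.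

Step 6
Reactants: 13 the phosphonate acetonide
Product: 14 methyl (5Z,7S)-2-(diethoxyphosphoryl)-7,8-dihydroxy-6-methyloct-5-enoate
Conditions: AcOH/THF/H2O (3:1:1), 45 °C
Reagents that add atoms: none
Why: Mild acid-catalysed acetal hydrolysis frees the 1,2-diol while the esters, the phosphonate and the allylic C–O stereocentre survive.

Step 7
Reactants: 14 the diol
Product: 15 methyl (5Z,7S)-2-(diethoxyphosphoryl)-6-methyl-7,8-bis[(triethylsilyl)oxy]oct-5-enoate
Conditions: TESCl (2.5 equiv), imidazole, CH2Cl2, 0 °C → rt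
Reagents that add atoms: chlorotriethylsilane CC[Si](Cl)(CC)CC
Why: Exhaustive silylation protects both hydroxyls as triethylsilyl ethers, the secondary one to serve through the Claisen step.

Step 8
Reactants: 15 the bis-silyl ether
Product: 16 methyl (5Z,7S)-2-(diethoxyphosphoryl)-6-methyl-8-oxo-7-[(triethylsilyl)oxy]oct-5-enoate
Conditions: (COCl)2, DMSO, CH2Cl2, −78 → −30 °C; Et3N, −78 → 0 °C; used at once
Reagents that add atoms: none
Why: Under Swern conditions a primary triethylsilyl ether is cleaved and oxidised directly to the aldehyde while the secondary silyl ether is retained, giving the α-silyloxy aldehyde without epimerisation.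

Step 9
Reactants: 16 the α-silyloxy aldehyde; 5 (1E)-1-iodo-2,6-dimethylhepta-1,5-diene
Product: 17 methyl (5Z,7S,8R,9E)-2-(diethoxyphosphoryl)-8-hydroxy-6,10,14-trimethyl-7-[(triethylsilyl)oxy]pentadeca-5,9,13-trienoate
Conditions: CrCl2 (6 equiv), NiCl2 (2 mol %), DMF, rt
Reagents that add atoms: none
Why: Nozaki–Hiyama–Kishi coupling tolerates the esters and the acidic phosphonoacetate C–H, and Felkin–Anh addition anti to the α-silyloxy group should set the new C8 carbinol as R (7,8-anti, expected about 4:1, epimers separated).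

Step 10
Reactants: 17 the (7S,8R) allylic alcohol
Product: 20 methyl (5Z,7R,8E,10S)-2-(diethoxyphosphoryl)-7-hydroxy-6,10,14-trimethyl-10-(2-oxoethyl)pentadeca-5,8,13-trienoate, via allyl vinyl ether 18 (not isolated), via silyl ether aldehyde 19 (not isolated)
Conditions: Hg(OAc)2 (0.3 equiv), ethyl vinyl ether, reflux; then PhMe, 120 °C, sealed tube; then HF·pyridine, pyridine, THF, 0 °C
Reagents that add atoms: ethyl vinyl ether C=COCC
Why: Transvinylation and Claisen rearrangement through a chair transition state with the C7 substituent equatorial form the C10–CH2 bond suprafacially, transferring the C8 (R) carbinol chirality to the quaternary C10 (S) and giving the 8E alkene; buffered HF then removes the silyl ether.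

Step 11
Reactants: 20 the hydroxy aldehyde
Product: 21 methyl 2-(diethoxyphosphoryl)-4-[(2R,3S)-3-[(1R,2E,4S)-1-hydroxy-4,8-dimethyl-4-(2-oxoethyl)nona-2,7-dien-1-yl]-3-methyloxiran-2-yl]butanoate
Conditions: Ti(OiPr)4 (1.2 equiv), t-BuOOH (2 equiv), 4 Å MS, CH2Cl2, −20 °C
Reagents that add atoms: tert-butyl hydroperoxide CC(C)(C)OO
Why: Hydroxyl-directed Ti(OiPr)4/TBHP epoxidation is chemoselective for the trisubstituted allylic alkene, and A(1,3) strain with the cis CH2 keeps the carbinol H in the alkene plane so that oxygen is delivered syn to the hydroxyl, giving the threo oxirane (expected about 5:1, separable).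

Step 12
Reactants: 21 the open-chain epoxy alcohol
Product: 22 methyl (1S,2R,3E,5S,7E,11R)-2-hydroxy-1,5-dimethyl-5-(4-methylpent-3-en-1-yl)-12-oxabicyclo[9.1.0]dodeca-3,7-diene-8-carboxylate
Conditions: LiCl (10 equiv), DBU (5 equiv), MeCN, 1 mM, slow addition, rt
Reagents that add atoms: none
Why: Intramolecular Horner–Wadsworth–Emmons olefination (Masamune–Roush) at high dilution closes the 11-membered ring and gives the E-enoate, in which the two ring carbons are cis on the new alkene, the geometry also favoured by ring strain.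

Step 13
Reactants: 22 the macrocyclic hydroxy ester
Product: 23 (1S,2R,3E,5S,7E,11R)-8-(hydroxymethyl)-1,5-dimethyl-5-(4-methylpent-3-en-1-yl)-12-oxabicyclo[9.1.0]dodeca-3,7-dien-2-ol
Conditions: DIBAL (4 equiv), CH2Cl2, −78 °C; Rochelle salt
Reagents that add atoms: none
Why: DIBAL at −78 °C reduces the conjugated ester 1,2 to the primary allylic alcohol faster than it opens the oxirane.

Step 14
Reactants: 23 the diol
Product: 24 (1S,2R,3E,5S,7E,11R)-1,5-dimethyl-5-(4-methylpent-3-en-1-yl)-8-{[(triethylsilyl)oxy]methyl}-12-oxabicyclo[9.1.0]dodeca-3,7-dien-2-ol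
Conditions: TESCl (1.05 equiv), imidazole, CH2Cl2, −40 → −20 °C
Reagents that add atoms: chlorotriethylsilane CC[Si](Cl)(CC)CC
Why: The unhindered primary allylic alcohol is silylated selectively over the secondary alcohol flanked by the quaternary oxirane carbon.

Step 15
Reactants: 24 the mono-silyl ether; 25 3-methylbut-2-enoic acid
Product: 27 (1R,2S,3E,5S,7E,11R)-8-(hydroxymethyl)-1,5-dimethyl-5-(4-methylpent-3-en-1-yl)-12-oxabicyclo[9.1.0]dodeca-3,7-dien-2-yl 3-methylbut-2-enoate, via silyl ether ester 26 (not isolated)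
Conditions: PPh3 (3 equiv), DIAD (3 equiv), 25 (3 equiv), PhMe, 0 °C → rt; then HF·pyridine, pyridine, THF, 0 °C
Reagents that add atoms: none
Why: Mitsunobu esterification proceeds by SN2 displacement of the activated allylic carbinol, inverting C2 from R to S as the 3-methylbut-2-enoate is installed, and buffered HF·pyridine then removes the primary silyl ether without opening the oxirane.

## Compound list

1 | 6-methylhept-5-en-2-one | CC(=O)CCC=C(C)C | starting material
2 | diethyl 6-methylhepta-1,5-dien-2-yl phosphate | C=C(CCC=C(C)C)OP(=O)(OCC)OCC | intermediate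
3 | 6-methylhept-5-en-1-yne | C#CCCC=C(C)C | intermediate
4 | [(1E)-2,6-dimethylhepta-1,5-dien-1-yl]dimethylalumane | CC(C)=CCC/C(C)=C/[Al](C)C | intermediate
5 | (1E)-1-iodo-2,6-dimethylhepta-1,5-diene | CC(C)=CCC/C(C)=C/I | intermediate
6 | methyl (4R)-2,2-dimethyl-1,3-dioxolane-4-carboxylate | COC(=O)[C@H]1COC(C)(C)O1 | starting material
7 | (4R)-N-methoxy-N,2,2-trimethyl-1,3-dioxolane-4-carboxamide | CON(C)C(=O)[C@H]1COC(C)(C)O1 | intermediate
8 | 1-[(4R)-2,2-dimethyl-1,3-dioxolan-4-yl]ethan-1-one | CC(=O)[C@H]1COC(C)(C)O1 | intermediate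
9 | (4-carboxybutyl)triphenylphosphonium bromide | OC(=O)CCCC[P+](c1ccccc1)(c1ccccc1)c1ccccc1.[Br-] | starting material
10 | sodium (5Z)-6-[(4S)-2,2-dimethyl-1,3-dioxolan-4-yl]hept-5-enoate | [Na+].[O-]C(=O)CCC/C=C(C)\[C@H]1COC(C)(C)O1 | intermediate
11 | methyl (5Z)-6-[(4S)-2,2-dimethyl-1,3-dioxolan-4-yl]hept-5-enoate | COC(=O)CCC/C=C(C)\[C@H]1COC(C)(C)O1 | intermediate
12 | methyl (5Z)-2-(diethoxyphosphanyl)-6-[(4S)-2,2-dimethyl-1,3-dioxolan-4-yl]hept-5-enoate | COC(=O)C(P(OCC)OCC)CC/C=C(C)\[C@H]1COC(C)(C)O1 | intermediate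
13 | methyl (5Z)-2-(diethoxyphosphoryl)-6-[(4S)-2,2-dimethyl-1,3-dioxolan-4-yl]hept-5-enoate | COC(=O)C(P(=O)(OCC)OCC)CC/C=C(C)\[C@H]1COC(C)(C)O1 | intermediate
14 | methyl (5Z,7S)-2-(diethoxyphosphoryl)-7,8-dihydroxy-6-methyloct-5-enoate | COC(=O)C(P(=O)(OCC)OCC)CC/C=C(C)\[C@H](O)CO | intermediate
15 | methyl (5Z,7S)-2-(diethoxyphosphoryl)-6-methyl-7,8-bis[(triethylsilyl)oxy]oct-5-enoate | COC(=O)C(P(=O)(OCC)OCC)CC/C=C(C)\[C@H](O[Si](CC)(CC)CC)CO[Si](CC)(CC)CC | intermediate
16 | methyl (5Z,7S)-2-(diethoxyphosphoryl)-6-methyl-8-oxo-7-[(triethylsilyl)oxy]oct-5-enoate | COC(=O)C(P(=O)(OCC)OCC)CC/C=C(C)\[C@H](O[Si](CC)(CC)CC)C=O | intermediate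
17 | methyl (5Z,7S,8R,9E)-2-(diethoxyphosphoryl)-8-hydroxy-6,10,14-trimethyl-7-[(triethylsilyl)oxy]pentadeca-5,9,13-trienoate | COC(=O)C(P(=O)(OCC)OCC)CC/C=C(C)\[C@H](O[Si](CC)(CC)CC)[C@H](O)/C=C(C)/CCC=C(C)C | intermediate
18 | methyl (5Z,7S,8R,9E)-2-(diethoxyphosphoryl)-8-(ethenyloxy)-6,10,14-trimethyl-7-[(triethylsilyl)oxy]pentadeca-5,9,13-trienoate | COC(=O)C(P(=O)(OCC)OCC)CC/C=C(C)\[C@H](O[Si](CC)(CC)CC)[C@H](OC=C)/C=C(C)/CCC=C(C)C | intermediate
19 | methyl (5Z,7R,8E,10S)-2-(diethoxyphosphoryl)-6,10,14-trimethyl-10-(2-oxoethyl)-7-[(triethylsilyl)oxy]pentadeca-5,8,13-trienoate | COC(=O)C(P(=O)(OCC)OCC)CC/C=C(C)\[C@H](O[Si](CC)(CC)CC)/C=C/[C@@](C)(CCC=C(C)C)CC=O | intermediate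
20 | methyl (5Z,7R,8E,10S)-2-(diethoxyphosphoryl)-7-hydroxy-6,10,14-trimethyl-10-(2-oxoethyl)pentadeca-5,8,13-trienoate | COC(=O)C(P(=O)(OCC)OCC)CC/C=C(C)\[C@H](O)/C=C/[C@@](C)(CCC=C(C)C)CC=O | intermediate
21 | methyl 2-(diethoxyphosphoryl)-4-[(2R,3S)-3-[(1R,2E,4S)-1-hydroxy-4,8-dimethyl-4-(2-oxoethyl)nona-2,7-dien-1-yl]-3-methyloxiran-2-yl]butanoate | O=CC[C@](C)(CCC=C(C)C)/C=C/[C@@H](O)[C@]1(C)O[C@@H]1CCC(P(=O)(OCC)OCC)C(=O)OC | intermediate
22 | methyl (1S,2R,3E,5S,7E,11R)-2-hydroxy-1,5-dimethyl-5-(4-methylpent-3-en-1-yl)-12-oxabicyclo[9.1.0]dodeca-3,7-diene-8-carboxylate | CC(C)=CCC[C@]1(C)/C=C/[C@@H](O)[C@]2(C)O[C@@H]2CC/C(C(=O)OC)=C\C1 | intermediate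
23 | (1S,2R,3E,5S,7E,11R)-8-(hydroxymethyl)-1,5-dimethyl-5-(4-methylpent-3-en-1-yl)-12-oxabicyclo[9.1.0]dodeca-3,7-dien-2-ol | CC(C)=CCC[C@]1(C)/C=C/[C@@H](O)[C@]2(C)O[C@@H]2CC/C(CO)=C\C1 | intermediate
24 | (1S,2R,3E,5S,7E,11R)-1,5-dimethyl-5-(4-methylpent-3-en-1-yl)-8-{[(triethylsilyl)oxy]methyl}-12-oxabicyclo[9.1.0]dodeca-3,7-dien-2-ol | CC(C)=CCC[C@]1(C)/C=C/[C@@H](O)[C@]2(C)O[C@@H]2CC/C(CO[Si](CC)(CC)CC)=C\C1 | intermediate
25 | 3-methylbut-2-enoic acid | CC(C)=CC(=O)O | starting material
26 | (1R,2S,3E,5S,7E,11R)-1,5-dimethyl-5-(4-methylpent-3-en-1-yl)-8-{[(triethylsilyl)oxy]methyl}-12-oxabicyclo[9.1.0]dodeca-3,7-dien-2-yl 3-methylbut-2-enoate | CC(C)=CCC[C@]1(C)/C=C/[C@H](OC(=O)C=C(C)C)[C@]2(C)O[C@@H]2CC/C(CO[Si](CC)(CC)CC)=C\C1 | intermediate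
27 | (1R,2S,3E,5S,7E,11R)-8-(hydroxymethyl)-1,5-dimethyl-5-(4-methylpent-3-en-1-yl)-12-oxabicyclo[9.1.0]dodeca-3,7-dien-2-yl 3-methylbut-2-enoate | CC(C)=CCC[C@]1(C)/C=C/[C@H](OC(=O)C=C(C)C)[C@]2(C)O[C@@H]2CC/C(CO)=C\C1 | target

## Summary

Total step count: 15. Longest linear sequence: 13 steps (steps 3–15, from 6); steps 1–2 make the vinyl iodide and join at step 9.

Steps most likely to fail:

**Step 9** (labile α-silyloxy β,γ-unsaturated aldehyde; only moderate Felkin selectivity expected). The fallback sets out from 16 and corrects the carbinol by inversion instead of relying on addition selectivity. The coupling is run as before and the unwanted 8S alcohol F1 is collected. It is then inverted by a Mitsunobu reaction with chloroacetic acid (PPh3, DIAD) to the 8R chloroacetate F2. Brief K2CO3/MeOH at 0 °C cleaves the chloroacetate and the route is rejoined at 17.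

**Step 12** (11-membered ring closure on a chain carrying a trisubstituted oxirane). The fallback sets out from 20 and closes the ring before the oxirane is made. The same olefination on the more flexible triene gives the macrocyclic trienol ester F3. Ti(OiPr)4/TBHP epoxidation directed by the ring hydroxyl, on the exposed face of the cis alkene, then gives 22, where the route is rejoined. This relies on ring-controlled rather than open-chain facial selectivity.

**Step 15** (SN2 inversion at a hindered allylic carbinol next to a quaternary oxirane carbon, inside the ring). The fallback sets out from 24 and replaces inversion by oxidation and reduction. Dess–Martin oxidation gives the epoxy enone F4. Zn(BH4)2 in Et2O at −20 °C reduces it under chelation with the oxirane oxygen to the erythro alcohol F5. Acylation with 3-methylbut-2-enoyl chloride, DMAP and pyridine rejoins the route at 26, which is desilylated as in step 15.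

## Further compounds

F1 | step 9 | methyl (5Z,7S,8S,9E)-2-(diethoxyphosphoryl)-8-hydroxy-6,10,14-trimethyl-7-[(triethylsilyl)oxy]pentadeca-5,9,13-trienoate | COC(=O)C(P(=O)(OCC)OCC)CC/C=C(C)\[C@H](O[Si](CC)(CC)CC)[C@@H](O)/C=C(C)/CCC=C(C)C
F2 | step 9 | methyl (5Z,7S,8R,9E)-8-[(chloroacetyl)oxy]-2-(diethoxyphosphoryl)-6,10,14-trimethyl-7-[(triethylsilyl)oxy]pentadeca-5,9,13-trienoate | COC(=O)C(P(=O)(OCC)OCC)CC/C=C(C)\[C@H](O[Si](CC)(CC)CC)[C@H](OC(=O)CCl)/C=C(C)/CCC=C(C)C
F3 | step 12 | methyl (1E,4S,5E,7R,8Z)-7-hydroxy-4,8-dimethyl-4-(4-methylpent-3-en-1-yl)cycloundeca-1,5,8-triene-1-carboxylate | CC(C)=CCC[C@]1(C)/C=C/[C@@H](O)/C(C)=C\CC/C(C(=O)OC)=C\C1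
F4 | step 15 | (1R,3E,5S,7E,11R)-1,5-dimethyl-5-(4-methylpent-3-en-1-yl)-8-{[(triethylsilyl)oxy]methyl}-12-oxabicyclo[9.1.0]dodeca-3,7-dien-2-one | CC(C)=CCC[C@]1(C)/C=C/C(=O)[C@]2(C)O[C@@H]2CC/C(CO[Si](CC)(CC)CC)=C\C1
F5 | step 15 | (1S,2S,3E,5S,7E,11R)-1,5-dimethyl-5-(4-methylpent-3-en-1-yl)-8-{[(triethylsilyl)oxy]methyl}-12-oxabicyclo[9.1.0]dodeca-3,7-dien-2-ol | CC(C)=CCC[C@]1(C)/C=C/[C@H](O)[C@]2(C)O[C@@H]2CC/C(CO[Si](CC)(CC)CC)=C\C1
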